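**Assumption:** the target SMILES has no stereocentres (squamatic acid is achiral), so no stereocontrol is needed. The sp3 centres in the cyclohexanedione intermediates 3 and 9 are racemic, tautomeric mixtures and are erased on aromatisation.

**Retrosynthetic overview**
- Target ⇐ hydrogenolysis of one benzyl ester ⇐ chlorite oxidation of the A-ring CHO (masked CO2H) ⇐ late depside (aryl ester) coupling of an A-ring salicylic acid with the free 4-OH of a B-ring benzyl ester.
- A-ring acid ⇐ ester hydrolysis ⇐ 4-O-methylation ⇐ chelation-directed C-3 formylation of methyl orsellinate ⇐ aromatisation ⇐ Michael–Dieckmann of methyl acetoacetate + methyl crotonate.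
- B-ring phenol ⇐ carboxylate benzylation ⇐ ester hydrolysis ⇐ methyl β-orsellinate ⇐ aromatisation ⇐ Michael–Dieckmann of methyl 3-oxopentanoate (methyl acetoacetate dianion + MeI) + methyl crotonate.
- Ring order: the two benzene rings are built independently (A-ring in steps 1–2, B-ring in steps 7–8) and joined only through the ester in step 11.

**A-ring branch**

Step 1
Reactants: 1 methyl acetoacetate; 2 methyl (E)-but-2-enoate (methyl crotonate)
Product: 3 methyl 6-methyl-2,4-dioxocyclohexane-1-carboxylate (methyl dihydroorsellinate; racemic, enol/diastereomer mixture)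
Conditions: NaOMe, MeOH, reflux; then aq. HCl, 0 °C
Reagents that add atoms: none (MeOH is lost)
Why: Michael addition of the acetoacetate enolate to the crotonate, then Dieckmann (Claisen) closure of the ketone CH3 onto the crotonate ester, driven by formation of the stable 1,3-dione enolate.

Step 2
Reactants: 3 methyl dihydroorsellinate
Product: 4 methyl 2,4-dihydroxy-6-methylbenzoate (methyl orsellinate)
Conditions: Hg(OAc)2 (2.2 equiv), NaOAc, AcOH, reflux
Reagents that add atoms: none
Why: Mercuric acetate dehydrogenation (α-mercuration/elimination of the enolised β-dicarbonyl) followed by tautomerisation gives the resorcylate, with aromatisation as the driving force.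

Step 3
Reactants: 4 methyl orsellinate
Product: 5 methyl 3-formyl-2,4-dihydroxy-6-methylbenzoate (methyl haematommate)
Conditions: Cl2CHOMe, TiCl4, CH2Cl2, −10 °C → rt; aq. HCl; separate from minor 5-formyl isomer
Reagents that add atoms: dichloromethyl methyl ether, COC(Cl)Cl (formyl carbon; the formyl O comes from it or from water, O, on work-up)
Why: Rieche formylation, in which the titanium phenoxide/ester chelate directs the electrophile to C-3 between the two hydroxyls; ester and phenols tolerate TiCl4.

Step 4
Reactants: 5 methyl haematommate
Product: 6 methyl 3-formyl-2-hydroxy-4-methoxy-6-methylbenzoate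
Conditions: MeI (1.05 equiv), K2CO3 (1.1 equiv), acetone, rt
Reagents that add atoms: iodomethane, CI
Why: Williamson etherification at the more acidic, less hindered 4-OH; the 2-OH is flanked by ester and formyl groups and strongly hydrogen-bonded, so it stays free with one equivalent of MeI.

Step 5
Reactants: 6 methyl 3-formyl-2-hydroxy-4-methoxy-6-methylbenzoate
Product: 7 3-formyl-2-hydroxy-4-methoxy-6-methylbenzoic acid
Conditions: KOH, DMSO/H2O, 65 °C, N2; then cold 1 M HCl (0 °C, pH 2)
Reagents that add atoms: water (as KOH/H2O), O
Why: BAc2 saponification of the hindered ester by DMSO-activated hydroxide; the phenoxide-conjugated aldehyde is inert to Cannizzaro, and cold acidification avoids decarboxylation.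

**B-ring branch**

Step 6
Reactants: 1 methyl acetoacetate
Product: 8 methyl 3-oxopentanoate
Conditions: NaH, THF, 0 °C; n-BuLi, 0 °C; MeI, 0 °C → rt; aq. HCl
Reagents that add atoms: iodomethane, CI
Why: Weiler dianion alkylation, which reacts only at the more basic terminal (γ) carbanion.

Step 7
Reactants: 8 methyl 3-oxopentanoate; 2 methyl crotonate
Product: 9 methyl 3,6-dimethyl-2,4-dioxocyclohexane-1-carboxylate (racemic, enol/diastereomer mixture)
Conditions: NaOMe, MeOH, reflux; then aq. HCl, 0 °C
Reagents that add atoms: none (MeOH is lost)
Why: Michael addition at C-2 of the keto ester, then Dieckmann closure of the ethyl-ketone CH2 onto the crotonate ester, which places the second methyl at C-3 between the two carbonyls.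

Step 8
Reactants: 9 methyl 3,6-dimethyl-2,4-dioxocyclohexane-1-carboxylate
Product: 10 methyl 2,4-dihydroxy-3,6-dimethylbenzoate (methyl β-orsellinate)
Conditions: Hg(OAc)2 (2.2 equiv), NaOAc, AcOH, reflux
Reagents that add atoms: none
Why: The same mercuric acetate dehydrogenation as step 2; mercuration/elimination occurs across C-1/C-6 (or C-5/C-6), so the blocked C-3 does not interfere.

Step 9
Reactants: 10 methyl β-orsellinate
Product: 11 2,4-dihydroxy-3,6-dimethylbenzoic acid
Conditions: KOH, DMSO/H2O, 70 °C, N2; then cold 1 M HCl (0 °C, pH 2), no heating of the free acid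
Reagents that add atoms: water (as KOH/H2O), O
Why: BAc2 saponification assisted by the neighbouring phenoxide; moderate temperature and cold acidification preserve the decarboxylation-prone acid.

Step 10
Reactants: 11 2,4-dihydroxy-3,6-dimethylbenzoic acid
Product: 12 benzyl 2,4-dihydroxy-3,6-dimethylbenzoate
Conditions: BnBr (1.05 equiv), KHCO3, DMF, rt → 40 °C
Reagents that add atoms: benzyl bromide, BrCc1ccccc1
Why: SN2 O-alkylation of the carboxylate; bicarbonate deprotonates only the acid, so both phenols stay free.

**Coupling and end game**

Step 11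
Reactants: 7 3-formyl-2-hydroxy-4-methoxy-6-methylbenzoic acid; 12 benzyl 2,4-dihydroxy-3,6-dimethylbenzoate
Product: 13 benzyl 4-[(3-formyl-2-hydroxy-4-methoxy-6-methylbenzoyl)oxy]-2-hydroxy-3,6-dimethylbenzoate
Conditions: (CF3CO)2O, anhydrous toluene, rt; aq. NaHCO3 work-up
Reagents that add atoms: none (water is lost)
Why: Mixed-anhydride esterification (depside coupling), in which the acyl trifluoroacetate of 7 acylates the only non-chelated phenol, the 4-OH of 12; the ester-chelated 2-OH groups of both partners stay free.

Step 12
Reactants: 13 depside aldehyde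
Product: 14 3-{[4-(benzyloxycarbonyl)-3-hydroxy-2,5-dimethylphenoxy]carbonyl}-2-hydroxy-6-methoxy-4-methylbenzoic acid
Conditions: NaClO2, NaH2PO4, 2-methyl-2-butene (excess), t-BuOH/THF/H2O, 0 °C → rt
Reagents that add atoms: sodium chlorite, [Na+].[O-]Cl=O
Why: Lindgren–Pinnick oxidation converts ArCHO to ArCO2H at pH 3–4 without touching the aryl or benzyl esters; the alkene scavenges HOCl to protect the phenolic rings from chlorination.

Step 13
Reactants: 14 mono-benzyl ester
Product: 15 squamatic acid (target)
Conditions: H2 (1 atm), 10% Pd/C, EtOAc, rt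
Reagents that add atoms: none
Why: Hydrogenolysis cleaves only the benzyl C–O bond (toluene lost); the depside ester, methyl ether and acids are inert, and no reducible aldehyde remains.

**Compound list**
1 | methyl acetoacetate (methyl 3-oxobutanoate) | COC(=O)CC(C)=O | starting material
2 | methyl (E)-but-2-enoate (methyl crotonate) | C/C=C/C(=O)OC | starting material
3 | methyl 6-methyl-2,4-dioxocyclohexane-1-carboxylate (racemic, tautomeric mixture) | COC(=O)C1C(C)CC(=O)CC1=O | intermediate
4 | methyl 2,4-dihydroxy-6-methylbenzoate (methyl orsellinate) | COC(=O)c1c(C)cc(O)cc1O | intermediate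
5 | methyl 3-formyl-2,4-dihydroxy-6-methylbenzoate (methyl haematommate) | COC(=O)c1c(C)cc(O)c(C=O)c1O | intermediate
6 | methyl 3-formyl-2-hydroxy-4-methoxy-6-methylbenzoate | COC(=O)c1c(C)cc(OC)c(C=O)c1O | intermediate
7 | 3-formyl-2-hydroxy-4-methoxy-6-methylbenzoic acid | COc1cc(C)c(C(=O)O)c(O)c1C=O | intermediate
8 | methyl 3-oxopentanoate | CCC(=O)CC(=O)OC | intermediate
9 | methyl 3,6-dimethyl-2,4-dioxocyclohexane-1-carboxylate (racemic, tautomeric mixture) | COC(=O)C1C(C)CC(=O)C(C)C1=O | intermediate
10 | methyl 2,4-dihydroxy-3,6-dimethylbenzoate (methyl β-orsellinate) | COC(=O)c1c(C)cc(O)c(C)c1O | intermediate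
11 | 2,4-dihydroxy-3,6-dimethylbenzoic acid | Cc1cc(O)c(C)c(O)c1C(=O)O | intermediate
12 | benzyl 2,4-dihydroxy-3,6-dimethylbenzoate | Cc1cc(O)c(C)c(O)c1C(=O)OCc1ccccc1 | intermediate
13 | benzyl 4-[(3-formyl-2-hydroxy-4-methoxy-6-methylbenzoyl)oxy]-2-hydroxy-3,6-dimethylbenzoate | COc1cc(C)c(C(=O)Oc2cc(C)c(C(=O)OCc3ccccc3)c(O)c2C)c(O)c1C=O | intermediate
14 | 3-{[4-(benzyloxycarbonyl)-3-hydroxy-2,5-dimethylphenoxy]carbonyl}-2-hydroxy-6-methoxy-4-methylbenzoic acid | COc1cc(C)c(C(=O)Oc2cc(C)c(C(=O)OCc3ccccc3)c(O)c2C)c(O)c1C(=O)O | intermediate
15 | squamatic acid | COc1cc(C)c(C(=O)Oc2cc(C)c(C(=O)O)c(O)c2C)c(O)c1C(=O)O | target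

**Total step count:** 13.
**Longest linear sequence:** 8 steps (steps 1–5 then 11–13; equally steps 6–10 then 11–13).

**Three steps most likely to fail**
1. Step 9 (and its sibling, step 5): the hindered, phenoxide-deactivated methyl ester may hydrolyse slowly, and the electron-rich salicylic acid may decarboxylate. Fallback: avoid the hydrolysis by exchanging the ester at the β-keto-ester stage. Heat 9 with BnOH (toluene, reflux, cat. DMAP, removal of MeOH; acyl-ketene transesterification) and then aromatise, which gives 12 directly.
2. Step 3: formylation may give too much of the 5-formyl isomer. Fallback: reverse the order. Mono-methylate 4 at the unchelated 4-OH (MeI, K2CO3), then use phenol-directed Mg-mediated ortho-formylation (MgCl2, Et3N, paraformaldehyde, MeCN, reflux). The only free position ortho to the remaining OH is C-3, so this leads straight to 6.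
3. Step 12: the late chlorite oxidation may chlorinate the phenolic rings or stall on the hindered, hydrogen-bonded aldehyde. Fallback: adjust the oxidation level before coupling.
   - Exchange the methyl ester of 3 for an allyl ester (allyl alcohol, toluene, reflux), then aromatise, formylate and O-methylate as before.
   - Pinnick-oxidise this monocyclic aldehyde and benzylate both the new acid and the 2-OH (BnBr, K2CO3).
   - Remove the allyl ester (Pd(PPh3)4, morpholine), couple the acid to 12 via the acid chloride, and finish with one global hydrogenolysis.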